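**Retrosynthetic overview**

1. The target comes from tris-MOM naphthol 21 by acid MOM removal and air oxidation of the quinol; 21 comes from tetralone 18 by dehydrogenation, and 18 from β-keto ester 17 by demethoxycarbonylation.
2. Feature used: the cresol ring C5'(OH)–C6'–C7'(CH3)–C8' is fused to a ring (C1'–C4', C4a', C8a') that is methyl orsellinate in disguise. C4a' carries the ester carbon (future C5'), C8a' carries the ring methyl (future C8'), and O4' and O2' are the two orsellinate oxygens.
3. Key disconnection: C8'–C7' and C6'–C5', by Michael–Dieckmann annulation of the laterally lithiated biaryl orsellinate 13 with methyl crotonate 14.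
4. The biaryl bond (quinone C3–C1') is made by Negishi coupling of bromo-orsellinate 4 with the arylzinc derived from the MOM-protected bromoquinol 10 (from plumbagin).
5. Ring order: both plumbagin rings and the orsellinate ring are bought; the only ring made is the cresol ring, closed in step 8 and aromatised in step 10.

Key step: step 8

Remark: the target carries no stereodescriptor, so the hindered biaryl axis (present from 13 onward) is taken as unspecified and is formed racemic; the one sp3 centre made in step 8 is removed in step 10. Primed locants are those of the naphthyl unit of the target.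

**Route**

Step 1
Reactants: 1 methyl orsellinate
Product: 2 methyl 2-hydroxy-4-(methoxymethoxy)-6-methylbenzoate
Conditions: MOMCl (1.05 equiv), i-Pr2NEt, CH2Cl2, 0 °C to rt
Reagents that add atoms: chloromethyl methyl ether (MOMCl), COCCl
Why: The 2-OH is locked in a hydrogen bond to the ester carbonyl, so O-alkylation (MOM protection) should take place selectively at the free 4-OH.

Step 2
Reactants: 2 methyl 2-hydroxy-4-(methoxymethoxy)-6-methylbenzoate
Product: 3 methyl 2-methoxy-4-(methoxymethoxy)-6-methylbenzoate
Conditions: MeI, K2CO3, DMF, 40 °C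
Reagents that add atoms: iodomethane, CI
Why: Williamson etherification of the remaining chelated phenol, which carbonate in a dipolar aprotic solvent deprotonates without touching the hindered ester or the MOM ether.

Step 3
Reactants: 3 methyl 2-methoxy-4-(methoxymethoxy)-6-methylbenzoate
Product: 4 methyl 3-bromo-6-methoxy-4-(methoxymethoxy)-2-methylbenzoate
Conditions: NBS (1.0 equiv), MeCN, 0 °C to rt, dark
Reagents that add atoms: N-bromosuccinimide, O=C1CCC(=O)N1Br
Why: Electrophilic aromatic bromination should go to the position para to OMe and ortho to OMOM (next to the ring methyl) and not between the two alkoxy groups, as in the bromination of 3,5-dimethoxytoluene.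

Step 4
Reactants: 5 plumbagin
Product: 6 5-methoxy-2-methylnaphthalene-1,4-dione (O-methylplumbagin)
Conditions: MeI, Ag2O, CH2Cl2, rt, dark
Reagents that add atoms: iodomethane, CI
Why: Purdie methylation with silver oxide etherifies the peri-chelated phenol under non-basic conditions that the quinone tolerates.

Step 5
Reactants: 6 5-methoxy-2-methylnaphthalene-1,4-dione
Product: 8 3-bromo-5-methoxy-2-methylnaphthalene-1,4-dione, via trans-dibromide 7 (not isolated)
Conditions: Br2, NaOAc, AcOH, rt
Reagents that add atoms: bromine, BrBr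
Why: Bromine addition across the quinone C2=C3 bond (anti, giving the racemic trans-dibromide) followed by acetate-induced dehydrobromination is the standard addition–elimination bromination of 2-methylnaphthoquinones, and C3 is the only quinone carbon bearing hydrogen.

Step 6
Reactants: 8 3-bromo-5-methoxy-2-methylnaphthalene-1,4-dione
Product: 10 3-bromo-5-methoxy-1,4-bis(methoxymethoxy)-2-methylnaphthalene, via hydroquinone 9 (not isolated)
Conditions: Na2S2O4, EtOAc/H2O, rt; then NaH, MOMCl, DMF, 0 °C to rt, under argon
Reagents that add atoms: chloromethyl methyl ether (MOMCl), COCCl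
Why: Dithionite reduction of the quinone followed by double Williamson alkylation of the quinol dianion (reductive protection) fixes the quinone as a base-stable bis-MOM ether.

Step 7
Reactants: 10 3-bromo-5-methoxy-1,4-bis(methoxymethoxy)-2-methylnaphthalene; 4 methyl 3-bromo-6-methoxy-4-(methoxymethoxy)-2-methylbenzoate
Product: 13 methyl 6-methoxy-3-[8-methoxy-1,4-bis(methoxymethoxy)-3-methylnaphthalen-2-yl]-4-(methoxymethoxy)-2-methylbenzoate, via aryllithium 11 (not isolated), via arylzinc chloride 12 (not isolated)
Conditions: 10, n-BuLi, THF, −78 °C; ZnCl2, −78 °C to rt; then 4, Pd2(dba)3, RuPhos (2-dicyclohexylphosphino-2',6'-diisopropoxybiphenyl), THF/NMP, 70 °C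
Reagents that add atoms: none
Why: Negishi coupling of an arylzinc halide with an aryl bromide under zerovalent palladium and a bulky dialkylbiarylphosphine is an established way to tetra-ortho-substituted biaryls, the ester is inert to the organozinc, and the new axis forms as a racemate.

Step 8
Reactants: 13 methyl 6-methoxy-3-[8-methoxy-1,4-bis(methoxymethoxy)-3-methylnaphthalen-2-yl]-4-(methoxymethoxy)-2-methylbenzoate; 14 methyl (E)-crotonate
Product: 17 methyl 1-hydroxy-8-methoxy-5-[8-methoxy-1,4-bis(methoxymethoxy)-3-methylnaphthalen-2-yl]-6-(methoxymethoxy)-3-methyl-3,4-dihydronaphthalene-2-carboxylate (enol form), via benzylic lithium 15 (not isolated), via Michael adduct enolate 16 (not isolated)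
Conditions: LiN(i-Pr)2 (1.2 equiv), THF, −78 °C; 14 (1.5 equiv), −78 to 0 °C; AcOH quench
Reagents that add atoms: none
Why: Lithium diisopropylamide removes a proton from the ring methyl ortho to the ester (lateral lithiation) to give a deeply coloured ortho-quinodimethane-type lithium enolate, which adds 1,4 to methyl crotonate and so forms C8'–C7'; the resulting ester enolate then attacks the neighbouring aryl ester and expels methoxide, forming C6'–C5'. The closest known reaction is the Michael–Dieckmann annulation of ortho-toluate anions with α,β-unsaturated esters, which gives 2-alkoxycarbonyl-1-tetralones. The six-membered ring is closed by a 6-exo-trig Dieckmann (intramolecular Claisen) acyl substitution, driven forward by deprotonation of the β-keto ester product by the released methoxide. The new centre C7' (C3 of 17) is set in the conjugate addition with no controlling element beyond a weak bias from the racemic biaryl axis, so a mixture of racemic diastereomers (and keto–enol tautomers) is expected; this does no harm because the centre is erased in step 10. The step needs regiocontrol only: the ester restricts deprotonation to its own ortho methyl (the naphthyl C-methyl has no carbonyl activation), and conjugate addition places the crotonate methyl on C7', meta to the future C5' hydroxyl. The ester, flanked by OMe and the methyl, is too hindered for amide attack or self-condensation, and all phenolic oxygens are masked as base-stable ethers.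

Step 9
Reactants: 17 methyl 1-hydroxy-8-methoxy-5-[8-methoxy-1,4-bis(methoxymethoxy)-3-methylnaphthalen-2-yl]-6-(methoxymethoxy)-3-methyl-3,4-dihydronaphthalene-2-carboxylate
Product: 18 8-methoxy-5-[8-methoxy-1,4-bis(methoxymethoxy)-3-methylnaphthalen-2-yl]-6-(methoxymethoxy)-3-methyl-3,4-dihydronaphthalen-1(2H)-one
Conditions: LiCl, H2O, DMSO, 130 °C, short reaction time
Reagents that add atoms: none
Why: Krapcho dealkoxycarbonylation (chloride attack on the ester methyl, loss of CO2 from the β-keto carboxylate, protonation by water) removes the ester under near-neutral conditions that aryl MOM ethers should survive.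

Step 10
Reactants: 18 8-methoxy-5-[8-methoxy-1,4-bis(methoxymethoxy)-3-methylnaphthalen-2-yl]-6-(methoxymethoxy)-3-methyl-3,4-dihydronaphthalen-1(2H)-one
Product: 21 8-methoxy-5-[8-methoxy-1,4-bis(methoxymethoxy)-3-methylnaphthalen-2-yl]-6-(methoxymethoxy)-3-methylnaphthalen-1-ol, via silyl enol ether 19 (not isolated), via naphthalen-1(4H)-one 20 (not isolated)
Conditions: LiN(SiMe3)2, TMSCl, THF, −78 °C; then Pd(OAc)2 (1.1 equiv), MeCN, rt
Reagents that add atoms: none
Why: Saegusa–Ito oxidation: the silyl enol ether gives a divalent-palladium enolate at C2, syn β-hydride elimination of H-3 gives the 2,3-enone, and this tautomerises to the naphthol, which removes the C3 stereocentre without any oxidant that would attack the electron-rich rings.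

Step 11
Reactants: 21 8-methoxy-5-[8-methoxy-1,4-bis(methoxymethoxy)-3-methylnaphthalen-2-yl]-6-(methoxymethoxy)-3-methylnaphthalen-1-ol
Product: 23 3-(2,5-dihydroxy-4-methoxy-7-methylnaphthalen-1-yl)-5-methoxy-2-methylnaphthalene-1,4-dione (CNP0246277.0), via hydroquinone 22 (not isolated)
Conditions: HCl, MeOH/THF, 45 °C; then air, rt
Reagents that add atoms: none
Why: Acid-catalysed acetal exchange removes all three MOM groups, and the freed 2,3-disubstituted naphthalene-1,4-diol should autoxidise in air to the quinone while the less electron-rich naphthol ring and both methyl ethers stay intact.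

**Compound list**

1 | methyl orsellinate (methyl 2,4-dihydroxy-6-methylbenzoate) | COC(=O)c1c(C)cc(O)cc1O | starting material
2 | methyl 2-hydroxy-4-(methoxymethoxy)-6-methylbenzoate | COC(=O)c1c(C)cc(OCOC)cc1O | intermediate
3 | methyl 2-methoxy-4-(methoxymethoxy)-6-methylbenzoate | COC(=O)c1c(C)cc(OCOC)cc1OC | intermediate
4 | methyl 3-bromo-6-methoxy-4-(methoxymethoxy)-2-methylbenzoate | COC(=O)c1c(OC)cc(OCOC)c(Br)c1C | intermediate
5 | plumbagin (5-hydroxy-2-methylnaphthalene-1,4-dione) | CC1=CC(=O)c2c(O)cccc2C1=O | starting material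
6 | 5-methoxy-2-methylnaphthalene-1,4-dione | COc1cccc2c1C(=O)C=C(C)C2=O | intermediate
7 | trans-2,3-dibromo-5-methoxy-2-methyl-2,3-dihydronaphthalene-1,4-dione (racemic, one enantiomer drawn) | COc1cccc2c1C(=O)[C@@H](Br)[C@](C)(Br)C2=O | intermediate
8 | 3-bromo-5-methoxy-2-methylnaphthalene-1,4-dione | COc1cccc2c1C(=O)C(Br)=C(C)C2=O | intermediate
9 | 3-bromo-5-methoxy-2-methylnaphthalene-1,4-diol | COc1cccc2c(O)c(C)c(Br)c(O)c12 | intermediate
10 | 3-bromo-5-methoxy-1,4-bis(methoxymethoxy)-2-methylnaphthalene | COCOc1c(C)c(Br)c(OCOC)c2c(OC)cccc12 | intermediate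
11 | [8-methoxy-1,4-bis(methoxymethoxy)-3-methylnaphthalen-2-yl]lithium | COCOc1c(C)c([Li])c(OCOC)c2c(OC)cccc12 | intermediate
12 | [8-methoxy-1,4-bis(methoxymethoxy)-3-methylnaphthalen-2-yl]zinc chloride | COCOc1c(C)c([Zn]Cl)c(OCOC)c2c(OC)cccc12 | intermediate
13 | methyl 6-methoxy-3-[8-methoxy-1,4-bis(methoxymethoxy)-3-methylnaphthalen-2-yl]-4-(methoxymethoxy)-2-methylbenzoate (racemic about the biaryl axis) | COC(=O)c1c(OC)cc(OCOC)c(-c2c(C)c(OCOC)c3cccc(OC)c3c2OCOC)c1C | intermediate
14 | methyl (E)-crotonate (methyl (E)-but-2-enoate) | C/C=C/C(=O)OC | starting material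
15 | benzylic lithium derivative of 13 (lithiated at the ring methyl ortho to the ester) | COC(=O)c1c(OC)cc(OCOC)c(-c2c(C)c(OCOC)c3cccc(OC)c3c2OCOC)c1C[Li] | intermediate
16 | lithium ester enolate of the Michael adduct, methyl 3-methyl-4-aryl-butanoate type (racemic at the methyl-bearing carbon, S drawn; enolate geometry undefined; both axial orientations) | COC(=O)c1c(OC)cc(OCOC)c(-c2c(C)c(OCOC)c3cccc(OC)c3c2OCOC)c1C[C@H](C)C=C(O[Li])OC | intermediate
17 | methyl 1-hydroxy-8-methoxy-5-[8-methoxy-1,4-bis(methoxymethoxy)-3-methylnaphthalen-2-yl]-6-(methoxymethoxy)-3-methyl-3,4-dihydronaphthalene-2-carboxylate (enol form; racemic at C3, 3S drawn; both axial orientations) | COC(=O)C1=C(O)c2c(OC)cc(OCOC)c(-c3c(C)c(OCOC)c4cccc(OC)c4c3OCOC)c2C[C@@H]1C | intermediate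
18 | 8-methoxy-5-[8-methoxy-1,4-bis(methoxymethoxy)-3-methylnaphthalen-2-yl]-6-(methoxymethoxy)-3-methyl-3,4-dihydronaphthalen-1(2H)-one (racemic at C3, 3S drawn; both axial orientations) | O=C1c2c(OC)cc(OCOC)c(-c3c(C)c(OCOC)c4cccc(OC)c4c3OCOC)c2C[C@H](C)C1 | intermediate
19 | trimethylsilyl enol ether of 18 (1-trimethylsilyloxy-3,4-dihydronaphthalene; racemic at C3, 3S drawn) | C[Si](C)(C)OC1=C[C@@H](C)Cc2c(-c3c(C)c(OCOC)c4cccc(OC)c4c3OCOC)c(OCOC)cc(OC)c12 | intermediate
20 | 8-methoxy-5-[8-methoxy-1,4-bis(methoxymethoxy)-3-methylnaphthalen-2-yl]-6-(methoxymethoxy)-3-methylnaphthalen-1(4H)-one | O=C1C=C(C)Cc2c(-c3c(C)c(OCOC)c4cccc(OC)c4c3OCOC)c(OCOC)cc(OC)c12 | intermediate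
21 | 8-methoxy-5-[8-methoxy-1,4-bis(methoxymethoxy)-3-methylnaphthalen-2-yl]-6-(methoxymethoxy)-3-methylnaphthalen-1-ol | Oc1cc(C)cc2c(-c3c(C)c(OCOC)c4cccc(OC)c4c3OCOC)c(OCOC)cc(OC)c12 | intermediate
22 | 3-(2,5-dihydroxy-4-methoxy-7-methylnaphthalen-1-yl)-5-methoxy-2-methylnaphthalene-1,4-diol | Oc1cc(C)cc2c(-c3c(C)c(O)c4cccc(OC)c4c3O)c(O)cc(OC)c12 | intermediate
23 | 3-(2,5-dihydroxy-4-methoxy-7-methylnaphthalen-1-yl)-5-methoxy-2-methylnaphthalene-1,4-dione (CNP0246277.0) | COc1cccc2c1C(=O)C(c1c(O)cc(OC)c3c(O)cc(C)cc13)=C(C)C2=O | target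

**Step count**

Total: 11 steps. Longest linear sequence: 8 steps (steps 1–3 or steps 4–6, then steps 7–11).

**Steps most likely to fail, with fallbacks**

Step 8 (key step). The benzylic anion lies between the ester and the perpendicular, doubly ortho-substituted naphthyl ring. Conjugate addition may therefore be slow and lose to proton transfer from the γ-position of the crotonate, with oligomerisation of the acceptor and return of 13. The fallback builds the ring before the biaryl bond, where the anion is flanked only by bromine. It sets out from 4: lateral lithiation with LiN(i-Pr)2 in THF at −78 °C and addition of 14 should give methyl 5-bromo-1-hydroxy-8-methoxy-6-(methoxymethoxy)-3-methyl-3,4-dihydronaphthalene-2-carboxylate F1. Heating with LiCl in wet DMSO should give 5-bromo-8-methoxy-6-(methoxymethoxy)-3-methyl-3,4-dihydronaphthalen-1(2H)-one F2. Negishi coupling of F2 with arylzinc chloride 12 (Pd2(dba)3, RuPhos, THF/NMP, 70 °C), which tolerates the ketone, brings the route back at 18.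

Step 7. Transmetalation and reductive elimination at a centre carrying four ortho substituents may be slow, so that protodemetalation of the arylzinc and homocoupling take over from cross-coupling. The fallback moves the coupling to the quinone oxidation level, where the electrophile is an activated vinylogous acyl bromide flanked by a flat carbonyl. It sets out from 4: Miyaura borylation (B2pin2, KOAc, Pd(OAc)2, SPhos, dioxane, 90 °C) should give methyl 6-methoxy-4-(methoxymethoxy)-2-methyl-3-(4,4,5,5-tetramethyl-1,3,2-dioxaborolan-2-yl)benzoate F3. Suzuki coupling with bromoquinone 8 (Pd(PPh3)4, K3PO4, dioxane/H2O, 80 °C) should give methyl 6-methoxy-3-(8-methoxy-3-methyl-1,4-dioxo-1,4-dihydronaphthalen-2-yl)-4-(methoxymethoxy)-2-methylbenzoate F4. Dithionite reduction to methyl 3-(1,4-dihydroxy-8-methoxy-3-methylnaphthalen-2-yl)-6-methoxy-4-(methoxymethoxy)-2-methylbenzoate F5, followed without isolation by NaH and MOMCl in DMF, returns to the route at 13.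

Step 9. At 130 °C the aryl MOM ethers may be lost through adventitious acid, and chloride may demethylate the methoxy group peri to the ketone. The fallback changes the ester so that it can be removed at room temperature. It sets out from 13: the annulation of step 8 is run with allyl (E)-crotonate in place of 14, to give prop-2-enyl 1-hydroxy-8-methoxy-5-[8-methoxy-1,4-bis(methoxymethoxy)-3-methylnaphthalen-2-yl]-6-(methoxymethoxy)-3-methyl-3,4-dihydronaphthalene-2-carboxylate F6. Deallylation and decarboxylation with catalytic Pd(PPh3)4 and morpholine in THF at rt (Tsuji conditions, zerovalent palladium) should give 18, where the route is rejoined.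

**Further compounds**

F1 | step 8 | methyl 5-bromo-1-hydroxy-8-methoxy-6-(methoxymethoxy)-3-methyl-3,4-dihydronaphthalene-2-carboxylate (racemic, 3S drawn) | COC(=O)C1=C(O)c2c(OC)cc(OCOC)c(Br)c2C[C@@H]1C
F2 | step 8 | 5-bromo-8-methoxy-6-(methoxymethoxy)-3-methyl-3,4-dihydronaphthalen-1(2H)-one (racemic, 3S drawn) | O=C1c2c(OC)cc(OCOC)c(Br)c2C[C@H](C)C1
F3 | step 7 | methyl 6-methoxy-4-(methoxymethoxy)-2-methyl-3-(4,4,5,5-tetramethyl-1,3,2-dioxaborolan-2-yl)benzoate | COC(=O)c1c(OC)cc(OCOC)c(B2OC(C)(C)C(C)(C)O2)c1C
F4 | step 7 | methyl 6-methoxy-3-(8-methoxy-3-methyl-1,4-dioxo-1,4-dihydronaphthalen-2-yl)-4-(methoxymethoxy)-2-methylbenzoate | COC(=O)c1c(OC)cc(OCOC)c(C2=C(C)C(=O)c3cccc(OC)c3C2=O)c1C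
F5 | step 7 | methyl 3-(1,4-dihydroxy-8-methoxy-3-methylnaphthalen-2-yl)-6-methoxy-4-(methoxymethoxy)-2-methylbenzoate | COC(=O)c1c(OC)cc(OCOC)c(-c2c(C)c(O)c3cccc(OC)c3c2O)c1C
F6 | step 9 | prop-2-enyl 1-hydroxy-8-methoxy-5-[8-methoxy-1,4-bis(methoxymethoxy)-3-methylnaphthalen-2-yl]-6-(methoxymethoxy)-3-methyl-3,4-dihydronaphthalene-2-carboxylate (enol form; racemic, 3S drawn) | C=CCOC(=O)C1=C(O)c2c(OC)cc(OCOC)c(-c3c(C)c(OCOC)c4cccc(OC)c4c3OCOC)c2C[C@@H]1C
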